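**Plan**

- Flavanone numbering is used (O1, C2, C3, C4, C4a, C5–C8, C8a; ring B primed). Going backwards, the two MOM ethers are removed first, then the C2–H bond (flavanone to flat flavone), then ring C is cut at O1–C2, C3–C4 and C4–C4a.
- This cut works because the C4 carbonyl carbon has no skeletal bonds other than those to C4a of ring A and to C3, and the ring oxygen O1 sits on C8a, ortho to C4a. Ring C can therefore be taken apart into an ortho-iodophenol, carbon monoxide and 4-ethynylanisole.
- The iodophenol goes back through its C–I bond, a silyl ether and the aryl–prenyl bond to phloroglucinol.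
- Forward: ring A is bought, the prenyl chain is joined by directed lithiation between two MOM ethers, and iodine is placed next to the one free hydroxyl. Ring C is then closed in a palladium-catalysed carbonylative three-component coupling that also brings in ring B.
- The only stereocenter (2S) comes from a ligand-controlled copper hydride conjugate reduction of the achiral flavone in the penultimate step; only a mild acidic deprotection follows.

Key step: step 6

Assumption: (S)-DTBM-SEGPHOS is taken to be the ligand enantiomer that directs hydride to the C2 face giving the 2S product; should a test reduction show the opposite sense, the (R)-ligand is used and nothing else changes.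

**Route**

Step 1
Reactants: 1 phloroglucinol
Product: 2 3,5-bis(methoxymethoxy)phenol
Conditions: MOMCl (2.0 equiv), i-Pr2NEt, DMF, 0 °C to rt; chromatography
Reagents that add atoms: chloromethyl methyl ether (MOMCl), COCCl
Why: Williamson-type O-alkylation of the phenol with the reactive chloromethyl ether is fast at oxygen, and with two equivalents the bis-ether should be the main component of a statistical mixture from which mono- and tris-ethers are separated, leaving free the one hydroxyl reserved to become O1.

Step 2
Reactants: 2 3,5-bis(methoxymethoxy)phenol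
Product: 3 triisopropyl[3,5-bis(methoxymethoxy)phenoxy]silane
Conditions: TIPSCl, imidazole, DMF, rt
Reagents that add atoms: chlorotriisopropylsilane (TIPSCl), CC(C)[Si](Cl)(C(C)C)C(C)C
Why: Imidazole-promoted O-silylation caps the last hydroxyl with a bulky, base-stable silyl ether that shields both flanking ring positions from lithiation and can later be removed by fluoride without touching the MOM acetals.

Step 3
Reactants: 3 triisopropyl[3,5-bis(methoxymethoxy)phenoxy]silane; 4 prenyl bromide (1-bromo-3-methylbut-2-ene)
Product: 6 triisopropyl[3,5-bis(methoxymethoxy)-4-(3-methylbut-2-enyl)phenoxy]silane, via aryllithium 5 (not isolated)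
Conditions: n-BuLi, THF, 0 °C; then 4, −78 °C to rt
Reagents that add atoms: none
Why: Directed ortho-metalation, in which the two MOM ethers cooperatively guide n-BuLi to the carbon between them (the silyl ether neither directs nor leaves room), gives aryllithium 5, which displaces bromide from the primary allylic carbon of 4 in an SN2 alkylation.

Step 4
Reactants: 6 triisopropyl[3,5-bis(methoxymethoxy)-4-(3-methylbut-2-enyl)phenoxy]silane
Product: 7 3,5-bis(methoxymethoxy)-4-(3-methylbut-2-enyl)phenol
Conditions: TBAF, AcOH, THF, 0 °C to rt
Reagents that add atoms: none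
Why: Fluoride-mediated cleavage of an aryl silyl ether, buffered with acetic acid so that the electron-rich phenoxide is not left exposed, should leave the MOM acetals and the alkene untouched.

Step 5
Reactants: 7 3,5-bis(methoxymethoxy)-4-(3-methylbut-2-enyl)phenol
Product: 8 2-iodo-3,5-bis(methoxymethoxy)-4-(3-methylbut-2-enyl)phenol
Conditions: NIS (1.0 equiv), MeCN, −20 to 0 °C, dark
Reagents that add atoms: N-iodosuccinimide (NIS), O=C1CCC(=O)N1I
Why: Electrophilic aromatic iodination ortho to the free hydroxyl of a phloroglucinol-type ring, which is far more nucleophilic than the trisubstituted alkene, should give one mono-iodide because the two open ring positions are equivalent by symmetry and only one equivalent of NIS is used.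

Step 6
Reactants: 8 2-iodo-3,5-bis(methoxymethoxy)-4-(3-methylbut-2-enyl)phenol; 9 4-ethynylanisole; 10 carbon monoxide
Product: 13 5,7-bis(methoxymethoxy)-4'-methoxy-6-(3-methylbut-2-enyl)flavone, via ortho-hydroxyaryl ynone 11 (not isolated), via diethylamino enaminone 12 (not isolated)
Conditions: PdCl2(dppf) (5 mol %; dppf = 1,1'-bis(diphenylphosphino)ferrocene), CO (20 bar), Et2NH, 120 °C
Reagents that add atoms: none
Why: Zerovalent palladium, formed in the flask from PdCl2(dppf), inserts into the C–I bond of 8, CO inserts to give the aroyl palladium species, and the amine-deprotonated alkyne 9 is transferred and reductively eliminated, so that C4a–C4 and C4–C3 are made and ynone 11 results. Diethylamine adds reversibly to 11 to give enaminone 12, and the free C8a hydroxyl then attacks C2 and expels the amine (addition–elimination), forming O1–C2 and closing ring C in a 6-endo mode (6-endo-trig on the enaminone) to flavone 13. The closest known reaction type is the palladium-catalysed carbonylative Sonogashira-type coupling and cyclisation of ortho-iodophenols with terminal arylalkynes in secondary amines. No stereocenter is formed. The step needs CO insertion to outrun direct alkynylation and 6-endo closure to outrun 5-exo closure to the aurone: CO pressure together with the electron-rich aryl group (fast migration to CO) should secure the first, and the amine-derived enaminone, in which C2 is the only electrophilic carbon within reach of the hydroxyl, should secure the second. The 6-prenyl regiochemistry is fixed by the substrate, since the hydroxyl para to the prenyl group is the only free one and both other ring oxygens are MOM-capped.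

Step 7
Reactants: 13 5,7-bis(methoxymethoxy)-4'-methoxy-6-(3-methylbut-2-enyl)flavone
Product: 15 (2S)-5,7-bis(methoxymethoxy)-4'-methoxy-6-(3-methylbut-2-enyl)flavanone, via silyl enol ether 14 (not isolated)
Conditions: Cu(OAc)2 (5 mol %), (S)-DTBM-SEGPHOS (5.5 mol %), (EtO)2MeSiH, toluene, 0 °C to rt; then AcOH, THF/H2O, 0 °C
Reagents that add atoms: none
Why: In this copper hydride asymmetric conjugate reduction the bisphosphine-ligated monovalent copper hydride delivers hydride to C2 of the enone from the face selected by the chiral ligand (catalyst control sets 2S), the enolate is held as silyl enol ether 14, which shields C4 from 1,2-reduction until buffered acidic hydrolysis, and the unactivated prenyl alkene is inert to the reagent.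

Step 8
Reactants: 15 (2S)-5,7-bis(methoxymethoxy)-4'-methoxy-6-(3-methylbut-2-enyl)flavanone
Product: 16 (2S)-5,7-dihydroxy-4'-methoxy-6-(3-methylbut-2-enyl)flavanone (target)
Conditions: 3 M aq HCl, MeOH, rt to 40 °C
Reagents that add atoms: none
Why: Acid-catalysed acetal exchange (MOM cleavage) passes both methoxymethyl groups to methanol under conditions that should be too mild for chroman formation from the prenyl group or for opening of ring C, so the 2S centre is carried through unchanged.

**Compound list**

1 | phloroglucinol (benzene-1,3,5-triol) | Oc1cc(O)cc(O)c1 | starting material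
2 | 3,5-bis(methoxymethoxy)phenol | COCOc1cc(O)cc(OCOC)c1 | intermediate
3 | triisopropyl[3,5-bis(methoxymethoxy)phenoxy]silane | COCOc1cc(O[Si](C(C)C)(C(C)C)C(C)C)cc(OCOC)c1 | intermediate
4 | prenyl bromide (1-bromo-3-methylbut-2-ene) | CC(C)=CCBr | starting material
5 | [2,6-bis(methoxymethoxy)-4-(triisopropylsilyloxy)phenyl]lithium, formed in the flask in step 3, not isolated | COCOc1cc(O[Si](C(C)C)(C(C)C)C(C)C)cc(OCOC)c1[Li] | intermediate
6 | triisopropyl[3,5-bis(methoxymethoxy)-4-(3-methylbut-2-enyl)phenoxy]silane | COCOc1cc(O[Si](C(C)C)(C(C)C)C(C)C)cc(OCOC)c1CC=C(C)C | intermediate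
7 | 3,5-bis(methoxymethoxy)-4-(3-methylbut-2-enyl)phenol | COCOc1cc(O)cc(OCOC)c1CC=C(C)C | intermediate
8 | 2-iodo-3,5-bis(methoxymethoxy)-4-(3-methylbut-2-enyl)phenol | COCOc1cc(O)c(I)c(OCOC)c1CC=C(C)C | intermediate
9 | 4-ethynylanisole (1-ethynyl-4-methoxybenzene) | COc1ccc(C#C)cc1 | starting material
10 | carbon monoxide | [C-]#[O+] | starting material
11 | 1-[6-hydroxy-2,4-bis(methoxymethoxy)-3-(3-methylbut-2-enyl)phenyl]-3-(4-methoxyphenyl)prop-2-yn-1-one, formed in the flask in step 6, not isolated | COc1ccc(C#CC(=O)c2c(O)cc(OCOC)c(CC=C(C)C)c2OCOC)cc1 | intermediate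
12 | (E)-3-(diethylamino)-1-[6-hydroxy-2,4-bis(methoxymethoxy)-3-(3-methylbut-2-enyl)phenyl]-3-(4-methoxyphenyl)prop-2-en-1-one, formed in the flask in step 6, not isolated | CCN(CC)/C(c1ccc(OC)cc1)=C/C(=O)c1c(O)cc(OCOC)c(CC=C(C)C)c1OCOC | intermediate
13 | 5,7-bis(methoxymethoxy)-4'-methoxy-6-(3-methylbut-2-enyl)flavone (2-(4-methoxyphenyl)-5,7-bis(methoxymethoxy)-6-(3-methylbut-2-enyl)chromen-4-one) | COc1ccc(-c2cc(=O)c3c(cc(OCOC)c(CC=C(C)C)c3OCOC)o2)cc1 | intermediate
14 | (2S)-4-[diethoxy(methyl)silyloxy]-2-(4-methoxyphenyl)-5,7-bis(methoxymethoxy)-6-(3-methylbut-2-enyl)-2H-chromene, formed in the flask in step 7, not isolated | COc1ccc([C@@H]2C=C(O[Si](C)(OCC)OCC)c3c(cc(OCOC)c(CC=C(C)C)c3OCOC)O2)cc1 | intermediate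
15 | (2S)-5,7-bis(methoxymethoxy)-4'-methoxy-6-(3-methylbut-2-enyl)flavanone | COc1ccc([C@@H]2CC(=O)c3c(cc(OCOC)c(CC=C(C)C)c3OCOC)O2)cc1 | intermediate
16 | (2S)-5,7-dihydroxy-4'-methoxy-6-(3-methylbut-2-enyl)flavanone | COc1ccc([C@@H]2CC(=O)c3c(cc(O)c(CC=C(C)C)c3O)O2)cc1 | target

**Count**

Total steps: 8. Longest linear sequence: 8 steps, from phloroglucinol 1 to target 16.

**Steps most likely to fail**

Step 7. The ligated copper hydride may discriminate poorly between the two faces of the flat pyranone. Hydride transfer to an enone that receives electron density from two oxygen atoms may be slow. C4 may be reduced further once the enolate is unmasked. The fallback sets out from flavone 13 and returns at 15. Conjugate reduction of 13 with LiBH(s-Bu)3 (L-Selectride) in THF at −78 °C should give racemic 5,7-bis(methoxymethoxy)-4'-methoxy-6-(3-methylbut-2-enyl)flavanone F1. Asymmetric transfer hydrogenation of F1 under dynamic kinetic resolution follows, with RuCl[(S,S)-TsDPEN](p-cymene), HCO2H/Et3N and a little DBU. The base racemises the slower-reacting enantiomer by reversible opening of ring C at O1–C2. By analogy with its sense for aryl ketones, the (S,S)-catalyst should deliver the 4S alcohol, and hydride attack trans to the aryl group makes this the cis-(2S,4S)-5,7-bis(methoxymethoxy)-4'-methoxy-6-(3-methylbut-2-enyl)flavan-4-ol F2. Dess–Martin periodinane buffered with NaHCO3 in CH2Cl2 then re-oxidises C4 and gives 15.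

Step 6. The aryl palladium species may be alkynylated before CO inserts, which leads on to a benzofuran. The aroyl palladium species may be captured by the amine. Ring closure may go 5-exo, and oxidative addition into the doubly ortho-substituted, electron-rich C–I bond may be slow. The fallback uses neither palladium nor CO. It sets out from phenol 7 (so that the iodination is bypassed as well), uses alkyne 9, and returns at ynone 11 and then 13. Magnesium-mediated ortho-formylation of 7 (MgCl2, Et3N, paraformaldehyde, MeCN, reflux) should give 6-hydroxy-2,4-bis(methoxymethoxy)-3-(3-methylbut-2-enyl)benzaldehyde F3. Alkyne 9 and n-BuLi in THF at −78 °C give lithium (4-methoxyphenyl)acetylide F4, used in excess because one equivalent is consumed by the phenol. Its addition to F3 gives racemic 1-[6-hydroxy-2,4-bis(methoxymethoxy)-3-(3-methylbut-2-enyl)phenyl]-3-(4-methoxyphenyl)prop-2-yn-1-ol F5 after NH4Cl quench. This acid-sensitive alcohol is taken on crude and oxidised with MnO2 in CH2Cl2 to ynone 11, which is now isolated. Et2NH in EtOH at rt then closes ring C by the same enaminone pathway to 13.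

Step 5. A second iodination may occur at the remaining open ring position. The very electron-rich phenol may be oxidised, or the iodonium source may attack the prenyl double bond. The fallback replaces electrophilic substitution by directed metalation; it sets out from 7 and returns at 8. O-Carbamoylation (NaH, ClCONEt2, THF) gives 3,5-bis(methoxymethoxy)-4-(3-methylbut-2-enyl)phenyl N,N-diethylcarbamate F6. Treatment with s-BuLi/TMEDA in THF at −78 °C lithiates the position between the carbamate and a MOM ether (both open positions are equivalent) to give [2-(diethylcarbamoyloxy)-4,6-bis(methoxymethoxy)-5-(3-methylbut-2-enyl)phenyl]lithium F7. Quenching with I2 at −78 °C gives 2-iodo-3,5-bis(methoxymethoxy)-4-(3-methylbut-2-enyl)phenyl N,N-diethylcarbamate F8. Hydrolysis of the carbamate (NaOH, EtOH/H2O, reflux) then gives 8.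

**Further compounds**

F1 | step 7 | racemic 5,7-bis(methoxymethoxy)-4'-methoxy-6-(3-methylbut-2-enyl)flavanone | COc1ccc(C2CC(=O)c3c(cc(OCOC)c(CC=C(C)C)c3OCOC)O2)cc1
F2 | step 7 | (2S,4S)-5,7-bis(methoxymethoxy)-4'-methoxy-6-(3-methylbut-2-enyl)flavan-4-ol (2,4-cis) | COc1ccc([C@@H]2C[C@H](O)c3c(cc(OCOC)c(CC=C(C)C)c3OCOC)O2)cc1
F3 | step 6 | 6-hydroxy-2,4-bis(methoxymethoxy)-3-(3-methylbut-2-enyl)benzaldehyde | O=Cc1c(O)cc(OCOC)c(CC=C(C)C)c1OCOC
F4 | step 6 | lithium (4-methoxyphenyl)acetylide | [Li]C#Cc1ccc(OC)cc1
F5 | step 6 | racemic 1-[6-hydroxy-2,4-bis(methoxymethoxy)-3-(3-methylbut-2-enyl)phenyl]-3-(4-methoxyphenyl)prop-2-yn-1-ol | COc1ccc(C#CC(O)c2c(O)cc(OCOC)c(CC=C(C)C)c2OCOC)cc1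
F6 | step 5 | 3,5-bis(methoxymethoxy)-4-(3-methylbut-2-enyl)phenyl N,N-diethylcarbamate | CCN(CC)C(=O)Oc1cc(OCOC)c(CC=C(C)C)c(OCOC)c1
F7 | step 5 | [2-(diethylcarbamoyloxy)-4,6-bis(methoxymethoxy)-5-(3-methylbut-2-enyl)phenyl]lithium | CCN(CC)C(=O)Oc1cc(OCOC)c(CC=C(C)C)c(OCOC)c1[Li]
F8 | step 5 | 2-iodo-3,5-bis(methoxymethoxy)-4-(3-methylbut-2-enyl)phenyl N,N-diethylcarbamate | CCN(CC)C(=O)Oc1cc(OCOC)c(CC=C(C)C)c(OCOC)c1I
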